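**Remarks on the chemistry (corrections and assumptions)**

- Locants: counted from the benzylic carbon, the ring A unit of the key-step precursor is 2-aroyl-3,4,6-trimethoxybenzyl. A "3,5,6-trimethoxybenzyl" name would put the lone methoxy group next to the aroyl group and would lead to the 3-methoxyquinone isomer. The SMILES of 17 has the correct 3,4,6 pattern, and that structure is used throughout.
- Atom numbers C1–C8a are those of the naphthoquinone of the target (ring A = C1–C4, C4a, C8a; ring B = C4a–C8a).
- 4-Benzyloxy-3-methoxybenzaldehyde and allyl acetoacetate are taken as purchasable; the former is otherwise one benzylation away from vanillin.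
- Precursor design: the skeleton and the benzyl ethers are kept. The ester that is lost before the key step is changed to an allyl ester so that 17 is released under neutral conditions.
- Racemic compounds are written with one enantiomer drawn.

## Structural features

Larreantin (23) is a 2-methoxy-1,4-naphthoquinone: ring A is the quinone ring (C1–C4, C4a, C8a) and ring B the fused benzenoid ring (C5–C8). Ring B carries three different carbon substituents on adjacent atoms: a 4-hydroxy-3-methoxybenzyl group at C6, a methyl group at C7 and a 4-hydroxy-3-methoxyphenyl group at C8, so only C5 bears hydrogen. The C8 aryl group is peri to the C1 carbonyl and the methoxy group sits on C2, so the ring A oxygen pattern must be placed with the correct sense relative to the ring B substituents. There is no stereocentre, and the C8–aryl axis (only hydrogens ortho on the guaiacyl ring) is not expected to be configurationally stable, so no stereochemistry has to be set. Fragile groups are the methoxyquinone (a reducible, nucleophile-sensitive vinylogous ester), the two free guaiacol-type phenols (easily oxidised) and the doubly benzylic CH2 on C6. The real difficulty is the crowded C6–C7–C8 edge with its fixed order of substituents, together with the regiochemistry of the ring A oxygenation. The key step exploits the fact that C7 and C8 are neighbouring sp2 carbons of ring B that each trace back to a ketone carbon (C7 to a methyl ketone, C8 to a diaryl ketone), linked through C6, C5, C4a and C8a as a 1,6-diketone.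

## Logic of the disconnections

23 ⇒ 21 (through 22). The two phenolic O–H bonds are traced back to O–benzyl bonds. Free guaiacols would not survive the oxidations of rings A and B, whereas benzyl ethers tolerate organolithium, hydride, low-valent titanium and one-electron oxidants and leave under neutral conditions. The demand is that hydrogenolysis also reduces the quinone, so the forward step passes through 22 and relies on aerial reoxidation.

21 ⇒ 20. The C1=O and C4=O bonds are traced back to aryl methyl ethers. Ring A becomes an inert trimethoxyarene for the whole construction and the quinone appears late. The forward oxidative demethylation must give the para-quinone, not the ortho-quinone, and must spare the other electron-rich rings and the C6 CH2.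

20 ⇒ 19. Hydrogen is returned to C5 and C6, leaving a single C7=C8 double bond in ring B. This is the oxidation level that a carbonyl coupling delivers; the C6 stereocentre it creates is erased again. The forward dehydrogenation must not touch the benzylic CH2.

19 ⇒ 17 (through 18). The C7=C8 bond is cut into two carbonyl groups. Ring B opens, and the tetrasubstituted alkene is replaced by a methyl ketone and a non-enolisable diaryl ketone on a chain where the order of the three substituents is fixed by connectivity. The forward step must join two electrophilic carbons reductively and intramolecularly.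

17 ⇒ 15 (through 16). The C6–H bond is traced back to a C6–CO2allyl bond. C6 becomes the central carbon of an acetoacetate, so both benzylic groups can be introduced by enolate chemistry. The forward decarboxylation must be neutral, because 17 holds an enolisable ketone close to a second carbonyl.

15 ⇒ 11 + 14. The C5–C6 bond is cut as an enolate alkylation. The cut separates the ring A/C8-aryl half from the C6/C7 half. The forward step must build a quaternary carbon with a hindered, ionisation-prone benzylic bromide.

14 ⇒ 4 + 12 (through 13). The bond between C6 and the CH2 of its benzyl group is cut as a reductive condensation. The same aldehyde 4 that supplies the C8 aryl group is used, and over-alkylation is impossible. The forward step must reduce the alkylidene without touching the ketone or the allyl ester.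

11 ⇒ 10 ⇒ 9 ⇒ 8. Only functional groups change: C–Br from C–OSi, ketone from carbinol, and a silyl ether to tell the two hydroxyl groups apart. The two benzylic carbons of 8 must end at different oxidation levels (C5 as a leaving group, C8 as a ketone). The demand is steric discrimination between a primary and a flanked diaryl carbinol.

8 ⇒ 7. Both C–OH groups are traced back to one lactone. This joins the two benzylic carbons in a stable, crystalline-type intermediate; the forward step is a plain hydride reduction.

7 ⇒ 3 + 4 (through 5 and 6). The C8–C8a bond is cut. The amide carbon of 3 is the future C5, and the ring position between the amide and a methoxy group is the future C8a. The forward metalation must occur there and not at the position between two methoxy groups.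

3 ⇒ 1 (through 2). The amide C–N bond is cut; 1 already carries the complete oxygen pattern of ring A in the correct sense.

## Other disconnections considered

Alternative 1: The cut removes three bonds at once, C4a–C8a, C5–C6 and C7–C8, and leads back to the enedione-tethered 1,7-diyne A2 and the butyne A3. Forward, [Rh(cod)2]BF4/BINAP (monovalent rhodium) would cyclotrimerise A2 with A3 by oxidative cyclisation of the diyne on rhodium, insertion of A3 and reductive elimination, giving the bis-silyl ether A1 with rings A and B formed together.
- In its favour: it is the most convergent plan. A1 is already at the quinone oxidation level, so only desilylation remains. On step economy after the key step, and on bonds and rings formed in one operation, it is better than the chosen plan. The metal is catalytic and no high dilution is needed, also a point for the alternative.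
- Against it here: A3 is a dialkyl alkyne whose two ends (methyl and arylmethyl) differ little in size or polarity. Its orientation relative to the two different termini of A2 is not obviously controlled, so the C6/C7-swapped isomer of A1 must be expected. In the chosen plan this order is fixed by connectivity in 17, which is the stronger position.
- A2 is a cross-conjugated bis-ynone on a cis-enedione with three Michael acceptors. It should be prone to geometric isomerisation, polymerisation and self-trimerisation, may deactivate the cationic catalyst by chelation, and its preparation is a problem of similar size to 17.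
- Comparison: both plans rest on well-precedented metal-mediated mechanisms. The alternative is shorter on paper but leaves a regiochemical question open at exactly the edge that defines the target.

Alternative 2: The cut is C4–C4a. It leads back to the cyclobutenone A5, which would come from the aryl bromide A6 (by halogen–metal exchange) and the methoxycyclobutenedione A7. Forward, heating A5 in xylene would cause 4π-electrocyclic ring opening, 6π-electrocyclisation of the ketene carbon onto C4a and tautomerisation to the hydroquinone A4; oxidation and desilylation would follow.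
- In its favour: the ring A oxygen pattern is built into A5, so the para-quinone with the methoxy group on C2 follows from connectivity. On this point the alternative is better than the chosen plan, whose step 12 must choose between para- and ortho-quinone.
- Closure can only go to C4a, because the other ortho position carries the C8 aryl group. The key step needs no reagent, and the end game is gentler than steps 11–13.
- Against it here: the alternative builds ring A, the easy ring, and assumes ring B complete. A6 is a 1,2,3,4-tetrasubstituted benzene with aryl, methyl and benzyl groups in fixed order, i.e. the hard part of the target undiminished.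
- The hindered ortho-aryl organometallic from A6 must also discriminate the two carbonyl groups of A7, and the new bond forms next to a peri aryl group.
- Comparison: the pericyclic cascade is mechanistically cleaner than a heterogeneous reductive coupling and superior on ring A regiochemistry. The chosen plan addresses the crowded C6–C7–C8 edge directly where the alternative postpones it. On step economy the alternative is probably equal at best once the route to A6 is counted.

Alternative 3: The cut is C5–C6 and C7–C8, leading to the aldehyde A9 and the ynone A10. Forward, irradiation at 365 nm would photoenolise A9 (1,5-hydrogen transfer from the diarylmethane CH2 to the excited formyl group). [4+2] cycloaddition of the photoenol form of A9 with A10 and acid-promoted loss of water would give the naphthalene A8.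
- In its favour: two C–C bonds and ring B with all three substituents are made in one step. The naphthalene level is reached directly, so no dehydrogenation step is needed; that is better than the chosen plan. Polarity dictates the regiochemistry (the hydroxyl-bearing terminus bonds to the acyl-bearing alkyne carbon, placing acyl at C6 and methyl at C7). No stoichiometric metal or high dilution is needed, also better.
- Against it here: A8 carries a C6 aroyl group, one oxidation level too high, so a diaryl ketone to CH2 reduction on a very electron-rich substrate is added.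
- A10 is a β-methyl ynone and a slow dienophile, and the diene terminus bears an aryl group, so trapping must compete with reketonisation of the photoenol form of A9. A10 also absorbs near 365 nm and may react photochemically itself.
- A9 still needs an ortho-functionalisation of ring A of the kind used in steps 1–2, so nothing is saved upstream.
- Comparison: equal in rings formed (one), better in bonds formed in the key step and in reaching the naphthalene directly, worse in the extra deoxygenation and in the predictability of the photochemical step. The overall step count should be similar.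

Key step: step 10

## Route

Step 1
Reactants: 1 2,4,5-trimethoxybenzoic acid
Product: 3 N,N-diethyl-2,4,5-trimethoxybenzamide, via 2,4,5-trimethoxybenzoyl chloride 2 (not isolated)
Conditions: (COCl)2, DMF (cat.), CH2Cl2, 0 °C → rt; concentrate; Et2NH, Et3N, CH2Cl2, 0 °C → rt
Reagents that add atoms: diethylamine, CCNCC; oxalyl chloride, ClC(=O)C(=O)Cl (chlorine of intermediate 2 only)
Why: Acid chloride formation followed by amidation; the tertiary diethylamide is the strongest readily made director for the metalation of step 2.

Step 2
Reactants: 3 N,N-diethyl-2,4,5-trimethoxybenzamide; 4 4-benzyloxy-3-methoxybenzaldehyde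
Product: 7 3-(4-benzyloxy-3-methoxyphenyl)-4,5,7-trimethoxyisobenzofuran-1(3H)-one (racemic), via the 2-lithiobenzamide 5 (not isolated), via the hydroxy amide 6 (not isolated)
Conditions: s-BuLi, TMEDA, THF, −78 °C; 4, −78 °C → rt; H2O; then TsOH·H2O (cat.), PhMe, 90 °C
Reagents that add atoms: sec-butyllithium, CCC(C)[Li] (lithium of intermediate 5 only)
Why: Directed ortho-metalation: the amide and the neighbouring methoxy group together direct lithiation to the one position flanked by the amide, in preference to the C–H between two methoxy groups. The aryllithium adds to 4 and acid-promoted lactonisation expels diethylamine; the carbinol centre forms racemic and is erased in step 5.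

Step 3
Reactants: 7 3-(4-benzyloxy-3-methoxyphenyl)-4,5,7-trimethoxyisobenzofuran-1(3H)-one
Product: 8 (4-benzyloxy-3-methoxyphenyl)[2-(hydroxymethyl)-3,5,6-trimethoxyphenyl]methanol (racemic)
Conditions: LiAlH4, THF, 0 °C → rt; basic aqueous work-up
Reagents that add atoms: none
Why: Hydride reduction of a lactone to the diol; aryl benzyl and methyl ethers are inert, and a basic work-up avoids acid-promoted closure of the electron-rich benzhydrol onto the primary alcohol.

Step 4
Reactants: 8 (4-benzyloxy-3-methoxyphenyl)[2-(hydroxymethyl)-3,5,6-trimethoxyphenyl]methanol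
Product: 9 (4-benzyloxy-3-methoxyphenyl)[2-(tert-butyldimethylsilyloxymethyl)-3,5,6-trimethoxyphenyl]methanol (racemic)
Conditions: TBSCl (1.05 equiv), imidazole, CH2Cl2, 0 °C
Reagents that add atoms: tert-butyldimethylsilyl chloride, CC(C)(C)[Si](C)(C)Cl
Why: Sterically controlled monosilylation: the primary hydroxyl reacts, while the diaryl carbinol flanked by two ortho substituents does not.

Step 5
Reactants: 9 (4-benzyloxy-3-methoxyphenyl)[2-(tert-butyldimethylsilyloxymethyl)-3,5,6-trimethoxyphenyl]methanol
Product: 10 (4-benzyloxy-3-methoxyphenyl)[2-(tert-butyldimethylsilyloxymethyl)-3,5,6-trimethoxyphenyl]methanone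
Conditions: Dess–Martin periodinane, CH2Cl2, rt
Reagents that add atoms: none
Why: Dess–Martin oxidation of a hindered secondary benzhydrol to the diaryl ketone; the silyl ether keeps the other benzylic carbon at the alcohol level, so no lactol or lactone can form.

Step 6
Reactants: 10 (4-benzyloxy-3-methoxyphenyl)[2-(tert-butyldimethylsilyloxymethyl)-3,5,6-trimethoxyphenyl]methanone
Product: 11 [2-(bromomethyl)-3,5,6-trimethoxyphenyl](4-benzyloxy-3-methoxyphenyl)methanone, i.e. 2-(4-benzyloxy-3-methoxybenzoyl)-3,4,6-trimethoxybenzyl bromide
Conditions: Ph3PBr2, CH2Cl2, 0 °C → rt; short silica plug; crude 11 used at once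
Reagents that add atoms: dibromotriphenylphosphorane, BrP(Br)(c1ccccc1)(c1ccccc1)c1ccccc1
Why: Direct Appel-type conversion of a benzylic silyl ether into the bromide through an alkoxyphosphonium bromide; this avoids the free hydroxy ketone, which could close to a cyclic hemiketal.

Step 7
Reactants: 4 4-benzyloxy-3-methoxybenzaldehyde; 12 allyl acetoacetate
Product: 14 allyl 2-(4-benzyloxy-3-methoxybenzyl)-3-oxobutanoate (racemic), via the Knoevenagel alkylidene 13 (not isolated)
Conditions: L-proline (20 mol%), Hantzsch ester (1.1 equiv), MeCN, rt
Reagents that add atoms: none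
Why: Proline-catalysed Knoevenagel condensation with in situ conjugate hydride transfer from the Hantzsch ester (three-component reductive alkylation); only the monoalkylated keto ester can form, and its stereocentre is racemic and labile.

Step 8
Reactants: 14 allyl 2-(4-benzyloxy-3-methoxybenzyl)-3-oxobutanoate; 11 2-(4-benzyloxy-3-methoxybenzoyl)-3,4,6-trimethoxybenzyl bromide
Product: 15 allyl 2-acetyl-2-(4-benzyloxy-3-methoxybenzyl)-3-[2-(4-benzyloxy-3-methoxybenzoyl)-3,4,6-trimethoxyphenyl]propanoate (racemic)
Conditions: NaH, THF–DMF, 0 °C; then 11, 0 °C → rt
Reagents that add atoms: none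
Why: C-alkylation of a stabilised β-keto ester enolate by an activated benzylic bromide forms the C5–C6 bond and a racemic quaternary carbon; with no hydrogen left on that carbon, no enolate can close onto the diaryl ketone.

Step 9
Reactants: 15 allyl 2-acetyl-2-(4-benzyloxy-3-methoxybenzyl)-3-[2-(4-benzyloxy-3-methoxybenzoyl)-3,4,6-trimethoxyphenyl]propanoate
Product: 17 3-[2-(4-benzyloxy-3-methoxybenzoyl)-3,4,6-trimethoxybenzyl]-4-(4-benzyloxy-3-methoxyphenyl)butan-2-one (racemic), via the β-keto acid 16 (not isolated)
Conditions: Pd(OAc)2 (5 mol%), PPh3, HCO2H, Et3N, THF, rt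
Reagents that add atoms: none
Why: Pd(OAc)2 (divalent palladium) is reduced in situ to zerovalent palladium, which ionises the allyl ester (Tsuji–Trost-type); formate reduces the allyl fragment to propene and the β-keto acid loses CO2 at room temperature. The near-neutral conditions avoid the retro-Claisen and aldol reactions that hydroxide would cause, and C6 forms racemic.

Step 10
Reactants: 17 3-[2-(4-benzyloxy-3-methoxybenzoyl)-3,4,6-trimethoxybenzyl]-4-(4-benzyloxy-3-methoxyphenyl)butan-2-one
Product: 19 6-(4-benzyloxy-3-methoxybenzyl)-8-(4-benzyloxy-3-methoxyphenyl)-1,2,4-trimethoxy-7-methyl-5,6-dihydronaphthalene (racemic), via the titanium pinacolate 18 (not isolated)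
Conditions: TiCl3(DME)1.5, Zn–Cu couple, DME, reflux (slurry preformed); 17 in DME by syringe pump over ca. 30 h (final ca. 5 mM); further reflux
Reagents that add atoms: titanium trichloride, Cl[Ti](Cl)Cl (titanium of intermediate 18 only)
Why: Low-valent titanium made from TiCl3 (trivalent titanium) and the Zn–Cu couple transfers electrons first to the diaryl ketone at C8, the more easily reduced and non-enolisable carbonyl, and the titanium-bound ketyl attacks the methyl ketone carbon C7 to give the cyclic pinacolate 18. At reflux both C–O bonds of 18 are cleaved on titanium, helped by the doubly aryl-stabilised position C8, releasing the tetrasubstituted C7=C8 alkene. The closest known reaction type is the intramolecular McMurry keto–keto coupling of diketones to cycloalkenes, which covers aryl ketone/alkyl ketone pairs and tetrasubstituted alkenes. Ring B closes as a six-membered carbocycle by reductive carbonyl–carbonyl coupling of a 1,6-diketone whose C8a–C4a edge is a rigid ortho-phenylene unit, so few rotatable bonds must be frozen. No stereocentre is created: the alkene is endocyclic with no E/Z question, and C6 stays racemic until step 11 removes it. The step needs cyclisation over intermolecular coupling, secured by slow addition at high dilution and by the ortho tether, and coupling over simple reduction of the diaryl ketone, favoured by the nearby second carbonyl. Aryl benzyl ethers, aryl methyl ethers and the diarylmethane CH2 are inert to the reagent, and any migration of the new double bond within ring B is harmless because every such isomer aromatises to 20.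

Step 11
Reactants: 19 6-(4-benzyloxy-3-methoxybenzyl)-8-(4-benzyloxy-3-methoxyphenyl)-1,2,4-trimethoxy-7-methyl-5,6-dihydronaphthalene
Product: 20 6-(4-benzyloxy-3-methoxybenzyl)-8-(4-benzyloxy-3-methoxyphenyl)-1,2,4-trimethoxy-7-methylnaphthalene
Conditions: DDQ (1.1 equiv), PhMe (dry), rt → 60 °C
Reagents that add atoms: none
Why: DDQ dehydrogenation: hydride abstraction from C5, benzylic to ring A and stabilised by its ortho and para methoxy groups, then loss of the C6 proton gives the naphthalene and removes the only stereocentre.

Step 12
Reactants: 20 6-(4-benzyloxy-3-methoxybenzyl)-8-(4-benzyloxy-3-methoxyphenyl)-1,2,4-trimethoxy-7-methylnaphthalene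
Product: 21 6-(4-benzyloxy-3-methoxybenzyl)-8-(4-benzyloxy-3-methoxyphenyl)-2-methoxy-7-methylnaphthalene-1,4-dione
Conditions: (NH4)2Ce(NO3)6 (2.5 equiv), MeCN–H2O, 0 °C
Reagents that add atoms: water, O
Why: Oxidative demethylation by (NH4)2Ce(NO3)6 (tetravalent cerium): one-electron oxidation of the most electron-rich ring, addition of water at C1 and C4 and loss of two methanol give the para-quinone, with the C2 methoxy group kept as a vinylogous ester. The benzyloxy-methoxyphenyl rings have higher oxidation potentials and should remain intact.

Step 13
Reactants: 21 6-(4-benzyloxy-3-methoxybenzyl)-8-(4-benzyloxy-3-methoxyphenyl)-2-methoxy-7-methylnaphthalene-1,4-dione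
Product: 23 larreantin, via the naphthalene-1,4-diol 22 (not isolated)
Conditions: H2 (1 atm), 10% Pd/C, EtOAc–MeOH, rt; filter; air, rt
Reagents that add atoms: none
Why: Hydrogenolysis of both benzyl ethers on Pd/C also reduces the quinone to the hydroquinone 22; autoxidation in air of this electron-rich naphthohydroquinone restores the quinone and leaves the two phenols free.

## Compound list

1 | 2,4,5-trimethoxybenzoic acid | COc1cc(OC)c(C(=O)O)cc1OC | starting material
2 | 2,4,5-trimethoxybenzoyl chloride | COc1cc(OC)c(C(=O)Cl)cc1OC | intermediate
3 | N,N-diethyl-2,4,5-trimethoxybenzamide | CCN(CC)C(=O)c1cc(OC)c(OC)cc1OC | intermediate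
4 | 4-benzyloxy-3-methoxybenzaldehyde | O=Cc1ccc(OCc2ccccc2)c(OC)c1 | starting material
5 | N,N-diethyl-2-lithio-3,4,6-trimethoxybenzamide | [Li]c1c(OC)c(OC)cc(OC)c1C(=O)N(CC)CC | intermediate
6 | N,N-diethyl-2-[(4-benzyloxy-3-methoxyphenyl)(hydroxy)methyl]-3,4,6-trimethoxybenzamide (racemic, one enantiomer drawn; formed as its lithium alkoxide) | CCN(CC)C(=O)c1c(OC)cc(OC)c(OC)c1[C@H](O)c1ccc(OCc2ccccc2)c(OC)c1 | intermediate
7 | 3-(4-benzyloxy-3-methoxyphenyl)-4,5,7-trimethoxyisobenzofuran-1(3H)-one (racemic, one enantiomer drawn) | O=C1O[C@H](c2ccc(OCc3ccccc3)c(OC)c2)c2c(OC)c(OC)cc(OC)c12 | intermediate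
8 | (4-benzyloxy-3-methoxyphenyl)[2-(hydroxymethyl)-3,5,6-trimethoxyphenyl]methanol (racemic, one enantiomer drawn) | OCc1c(OC)cc(OC)c(OC)c1[C@H](O)c1ccc(OCc2ccccc2)c(OC)c1 | intermediate
9 | (4-benzyloxy-3-methoxyphenyl)[2-(tert-butyldimethylsilyloxymethyl)-3,5,6-trimethoxyphenyl]methanol (racemic, one enantiomer drawn) | CC(C)(C)[Si](C)(C)OCc1c(OC)cc(OC)c(OC)c1[C@H](O)c1ccc(OCc2ccccc2)c(OC)c1 | intermediate
10 | (4-benzyloxy-3-methoxyphenyl)[2-(tert-butyldimethylsilyloxymethyl)-3,5,6-trimethoxyphenyl]methanone | CC(C)(C)[Si](C)(C)OCc1c(OC)cc(OC)c(OC)c1C(=O)c1ccc(OCc2ccccc2)c(OC)c1 | intermediate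
11 | [2-(bromomethyl)-3,5,6-trimethoxyphenyl](4-benzyloxy-3-methoxyphenyl)methanone (2-(4-benzyloxy-3-methoxybenzoyl)-3,4,6-trimethoxybenzyl bromide) | BrCc1c(OC)cc(OC)c(OC)c1C(=O)c1ccc(OCc2ccccc2)c(OC)c1 | intermediate
12 | allyl acetoacetate (prop-2-en-1-yl 3-oxobutanoate) | C=CCOC(=O)CC(C)=O | starting material
13 | allyl 2-(4-benzyloxy-3-methoxybenzylidene)-3-oxobutanoate (E/Z mixture expected, Z drawn) | C=CCOC(=O)/C(C(C)=O)=C\c1ccc(OCc2ccccc2)c(OC)c1 | intermediate
14 | allyl 2-(4-benzyloxy-3-methoxybenzyl)-3-oxobutanoate (racemic, configurationally labile, one enantiomer drawn) | C=CCOC(=O)[C@@H](Cc1ccc(OCc2ccccc2)c(OC)c1)C(C)=O | intermediate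
15 | allyl 2-acetyl-2-(4-benzyloxy-3-methoxybenzyl)-3-[2-(4-benzyloxy-3-methoxybenzoyl)-3,4,6-trimethoxyphenyl]propanoate (racemic, one enantiomer drawn) | C=CCOC(=O)[C@](Cc1ccc(OCc2ccccc2)c(OC)c1)(Cc1c(OC)cc(OC)c(OC)c1C(=O)c1ccc(OCc2ccccc2)c(OC)c1)C(C)=O | intermediate
16 | 2-acetyl-2-(4-benzyloxy-3-methoxybenzyl)-3-[2-(4-benzyloxy-3-methoxybenzoyl)-3,4,6-trimethoxyphenyl]propanoic acid (racemic, one enantiomer drawn) | OC(=O)[C@](Cc1ccc(OCc2ccccc2)c(OC)c1)(Cc1c(OC)cc(OC)c(OC)c1C(=O)c1ccc(OCc2ccccc2)c(OC)c1)C(C)=O | intermediate
17 | 3-[2-(4-benzyloxy-3-methoxybenzoyl)-3,4,6-trimethoxybenzyl]-4-(4-benzyloxy-3-methoxyphenyl)butan-2-one (racemic, one enantiomer drawn) | COc1cc(OC)c(C[C@@H](Cc2ccc(OCc3ccccc3)c(OC)c2)C(C)=O)c(C(=O)c2ccc(OCc3ccccc3)c(OC)c2)c1OC | intermediate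
18 | titanium pinacolate of 17, drawn schematically as the cyclic titanium 7,8-diolate of 6-(4-benzyloxy-3-methoxybenzyl)-8-(4-benzyloxy-3-methoxyphenyl)-1,2,4-trimethoxy-7-methyl-5,6,7,8-tetrahydronaphthalene-7,8-diol (diastereomer mixture, one drawn) | COc1cc(OC)c2C[C@@H](Cc3ccc(OCc4ccccc4)c(OC)c3)[C@]3(C)O[Ti]O[C@]3(c3ccc(OCc4ccccc4)c(OC)c3)c2c1OC | intermediate
19 | 6-(4-benzyloxy-3-methoxybenzyl)-8-(4-benzyloxy-3-methoxyphenyl)-1,2,4-trimethoxy-7-methyl-5,6-dihydronaphthalene (racemic, one enantiomer drawn) | COc1cc(OC)c2C[C@@H](Cc3ccc(OCc4ccccc4)c(OC)c3)C(C)=C(c3ccc(OCc4ccccc4)c(OC)c3)c2c1OC | intermediate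
20 | 6-(4-benzyloxy-3-methoxybenzyl)-8-(4-benzyloxy-3-methoxyphenyl)-1,2,4-trimethoxy-7-methylnaphthalene | COc1cc(OC)c2cc(Cc3ccc(OCc4ccccc4)c(OC)c3)c(C)c(-c3ccc(OCc4ccccc4)c(OC)c3)c2c1OC | intermediate
21 | 6-(4-benzyloxy-3-methoxybenzyl)-8-(4-benzyloxy-3-methoxyphenyl)-2-methoxy-7-methylnaphthalene-1,4-dione | COC1=CC(=O)c2cc(Cc3ccc(OCc4ccccc4)c(OC)c3)c(C)c(-c3ccc(OCc4ccccc4)c(OC)c3)c2C1=O | intermediate
22 | 6-(4-hydroxy-3-methoxybenzyl)-8-(4-hydroxy-3-methoxyphenyl)-2-methoxy-7-methylnaphthalene-1,4-diol | COc1cc(O)c2cc(Cc3ccc(O)c(OC)c3)c(C)c(-c3ccc(O)c(OC)c3)c2c1O | intermediate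
23 | larreantin, 6-(4-hydroxy-3-methoxybenzyl)-8-(4-hydroxy-3-methoxyphenyl)-2-methoxy-7-methylnaphthalene-1,4-dione | COC1=CC(=O)c2cc(Cc3ccc(O)c(OC)c3)c(C)c(-c3ccc(O)c(OC)c3)c2C1=O | target

## Step count and least certain steps

Total steps: 13. Longest linear sequence: 12 steps (steps 1–6 and 8–13, from 1); step 7 is a one-step branch.

Step 10 (key step). What may go wrong: intermolecular coupling to dimers and oligomers if the stationary concentration of 17 is not kept low; arrest at the pinacolate stage through incomplete deoxygenation of the hindered ditertiary diolate; simple reduction of the diaryl ketone before it meets the second carbonyl; Lewis-acid-promoted aldol closure of the C6 enol onto C8. Fallback (stepwise coupling, then separate deoxygenation): setting out from 17, SmI2 (divalent samarium) in THF with t-BuOH should effect ketyl–carbonyl pinacol cyclisation, expected through a chelated transition state to give the cis-7,8-diol F1. F1 would be converted with 1,1′-thiocarbonyldiimidazole and DMAP in hot toluene into the cyclic thionocarbonate F2. Corey–Winter fragmentation of F2 with P(OMe)3 at reflux would give the alkene and re-enter the route at 19.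

Step 8. What may go wrong: ionisation of the benzylic bromide 11, which is activated by ortho and para methoxy groups, before or during the alkylation. This would lead to self-condensation, capture of the cation by the neighbouring ketone oxygen, or O-alkylation of the enolate. C–C bond formation may also be slow, because a quaternary carbon is made with a doubly ortho-substituted electrophile. Fallback (the ring A unit is attached by condensation instead of substitution): setting out from 8, Swern oxidation with excess reagent, both hydroxyl groups being activated before Et3N is added, should give the keto aldehyde F3. Proline-catalysed Knoevenagel condensation of F3 with 12 in the presence of Hantzsch ester should give the monoalkylated keto ester F4. In parallel, 4 would be reduced with NaBH4 to 4-benzyloxy-3-methoxybenzyl alcohol F5 and converted with SOCl2 into 4-benzyloxy-3-methoxybenzyl chloride F6. Alkylation of the sodium enolate of F4 (NaH, NaI cat., THF–DMF) with F6, an unhindered electrophile, returns to the route at 15. The weak point of this fallback is possible closure of the F4 enolate onto the ortho diaryl ketone.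

Step 11. What may go wrong: over-oxidation, by hydride abstraction from the doubly benzylic CH2 on C6 of the product (followed by oxygenation there if water is present) or by oxidative coupling of the very electron-rich trimethoxynaphthalene. Fallback (ring A is oxidised first and ring B aromatises by tautomerisation): setting out from 19, (NH4)2Ce(NO3)6 in MeCN–H2O should give the dihydroquinone F7, whose C5–H is vinylogously acidic. A trace of Et3N should isomerise F7 to the naphthalene-1,4-diol F8, and air or a further portion of the cerium reagent should oxidise F8 to the quinone, re-entering the route at 21 and bypassing 20.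

Step 12. What may go wrong: hydrolysis of the radical cation with the wrong regiochemistry (water adding at C2 instead of C4, leading to the ortho-quinone), competing oxidation of the benzyloxy-methoxyphenyl rings or of the C6 CH2, and ring nitration. Fallback (two-electron anodic route through a bisketal): setting out from 20, anodic oxidation at a platinum anode in KOH/MeOH should add methoxide at C1 and C4 to give the quinone bisketal F9. Mild aqueous acid (AcOH–H2O–acetone) should hydrolyse both ketal groups and return to the route at 21.

## Further compounds

F1 | step 10 | cis-6-(4-benzyloxy-3-methoxybenzyl)-8-(4-benzyloxy-3-methoxyphenyl)-1,2,4-trimethoxy-7-methyl-5,6,7,8-tetrahydronaphthalene-7,8-diol (racemic, one diastereomer drawn) | COc1cc(OC)c2C[C@@H](Cc3ccc(OCc4ccccc4)c(OC)c3)[C@](C)(O)[C@@](O)(c3ccc(OCc4ccccc4)c(OC)c3)c2c1OC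
F2 | step 10 | cyclic thionocarbonate of F1 (7,8-O,O-thiocarbonyl derivative; racemic, one diastereomer drawn) | COc1cc(OC)c2C[C@@H](Cc3ccc(OCc4ccccc4)c(OC)c3)[C@]3(C)OC(=S)O[C@]3(c3ccc(OCc4ccccc4)c(OC)c3)c2c1OC
F3 | step 8 | 2-(4-benzyloxy-3-methoxybenzoyl)-3,4,6-trimethoxybenzaldehyde | O=Cc1c(OC)cc(OC)c(OC)c1C(=O)c1ccc(OCc2ccccc2)c(OC)c1
F4 | step 8 | allyl 2-[2-(4-benzyloxy-3-methoxybenzoyl)-3,4,6-trimethoxybenzyl]-3-oxobutanoate (racemic, one enantiomer drawn) | C=CCOC(=O)[C@@H](Cc1c(OC)cc(OC)c(OC)c1C(=O)c1ccc(OCc2ccccc2)c(OC)c1)C(C)=O
F5 | step 8 | 4-benzyloxy-3-methoxybenzyl alcohol | OCc1ccc(OCc2ccccc2)c(OC)c1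
F6 | step 8 | 4-benzyloxy-3-methoxybenzyl chloride | ClCc1ccc(OCc2ccccc2)c(OC)c1
F7 | step 11 | 6-(4-benzyloxy-3-methoxybenzyl)-8-(4-benzyloxy-3-methoxyphenyl)-2-methoxy-7-methyl-5,6-dihydronaphthalene-1,4-dione (racemic, one enantiomer drawn) | COC1=CC(=O)C2=C(C1=O)C(c1ccc(OCc3ccccc3)c(OC)c1)=C(C)[C@H](Cc1ccc(OCc3ccccc3)c(OC)c1)C2
F8 | step 11 | 6-(4-benzyloxy-3-methoxybenzyl)-8-(4-benzyloxy-3-methoxyphenyl)-2-methoxy-7-methylnaphthalene-1,4-diol | COc1cc(O)c2cc(Cc3ccc(OCc4ccccc4)c(OC)c3)c(C)c(-c3ccc(OCc4ccccc4)c(OC)c3)c2c1O
F9 | step 12 | 6-(4-benzyloxy-3-methoxybenzyl)-8-(4-benzyloxy-3-methoxyphenyl)-1,1,2,4,4-pentamethoxy-7-methyl-1,4-dihydronaphthalene | COC1=CC(OC)(OC)c2cc(Cc3ccc(OCc4ccccc4)c(OC)c3)c(C)c(-c3ccc(OCc4ccccc4)c(OC)c3)c2C1(OC)OC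
A1 | alternative 1 | larreantin bis(tert-butyldimethylsilyl) ether | COC1=CC(=O)c2cc(Cc3ccc(O[Si](C)(C)C(C)(C)C)c(OC)c3)c(C)c(-c3ccc(O[Si](C)(C)C(C)(C)C)c(OC)c3)c2C1=O
A2 | alternative 1 | 1-[4-(tert-butyldimethylsilyloxy)-3-methoxyphenyl]-4-methoxyoct-4-ene-1,7-diyne-3,6-dione with the two acyl groups cis (formally 4E) | C#CC(=O)/C=C(/OC)C(=O)C#Cc1ccc(O[Si](C)(C)C(C)(C)C)c(OC)c1
A3 | alternative 1 | 4-(but-2-yn-1-yl)-1-(tert-butyldimethylsilyloxy)-2-methoxybenzene | CC#CCc1ccc(O[Si](C)(C)C(C)(C)C)c(OC)c1
A4 | alternative 2 | 6-[4-(tert-butyldimethylsilyloxy)-3-methoxybenzyl]-8-[4-(tert-butyldimethylsilyloxy)-3-methoxyphenyl]-2-methoxy-7-methylnaphthalene-1,4-diol | COc1cc(O)c2cc(Cc3ccc(O[Si](C)(C)C(C)(C)C)c(OC)c3)c(C)c(-c3ccc(O[Si](C)(C)C(C)(C)C)c(OC)c3)c2c1O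
A5 | alternative 2 | 4-hydroxy-3-methoxy-4-{4-[4-(tert-butyldimethylsilyloxy)-3-methoxybenzyl]-2-[4-(tert-butyldimethylsilyloxy)-3-methoxyphenyl]-3-methylphenyl}cyclobut-2-en-1-one (racemic, one enantiomer drawn) | COC1=CC(=O)[C@@]1(O)c1ccc(Cc2ccc(O[Si](C)(C)C(C)(C)C)c(OC)c2)c(C)c1-c1ccc(O[Si](C)(C)C(C)(C)C)c(OC)c1
A6 | alternative 2 | 1-bromo-4-[4-(tert-butyldimethylsilyloxy)-3-methoxybenzyl]-2-[4-(tert-butyldimethylsilyloxy)-3-methoxyphenyl]-3-methylbenzene | Brc1ccc(Cc2ccc(O[Si](C)(C)C(C)(C)C)c(OC)c2)c(C)c1-c1ccc(O[Si](C)(C)C(C)(C)C)c(OC)c1
A7 | alternative 2 | 3-methoxycyclobut-3-ene-1,2-dione | COC1=CC(=O)C1=O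
A8 | alternative 3 | (4-benzyloxy-3-methoxyphenyl)[8-(4-benzyloxy-3-methoxyphenyl)-1,2,4-trimethoxy-7-methylnaphthalen-6-yl]methanone | COc1cc(OC)c2cc(C(=O)c3ccc(OCc4ccccc4)c(OC)c3)c(C)c(-c3ccc(OCc4ccccc4)c(OC)c3)c2c1OC
A9 | alternative 3 | 2-(4-benzyloxy-3-methoxybenzyl)-3,4,6-trimethoxybenzaldehyde | COc1cc(OC)c(C=O)c(Cc2ccc(OCc3ccccc3)c(OC)c2)c1OC
A10 | alternative 3 | 1-(4-benzyloxy-3-methoxyphenyl)but-2-yn-1-one | CC#CC(=O)c1ccc(OCc2ccccc2)c(OC)c1
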